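## Retrosynthetic overview

- The target is a 7-methoxycoumarin (ring A benzene, ring B pyranone). C8 of ring A bears the acyl carbon C1' and sits between the C7 methoxy group and the C8a–O1 oxygen. This contiguous O/acyl/OMe 1,2,3-pattern is the feature the plan rests on.
- The senecioate at the C2' oxygen is removed first. Ring B is then opened at C4–C4a (6-endo-dig hydroarylation of an aryl propiolate) and at O1–C2 (phenol esterification).
- The remaining 2-hydroxy-6-methoxyphenyl ketone is cut at O1–C8a and C8–C1' into 3-methoxybenzyne and a carboxylic acid, which is an aryne insertion into the acid C–O bond.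
- The acid is the O-MOM ether of (R)-2-hydroxy-3-methylbutanoic acid, the chiral-pool source of C2'. Ring A is bought with the aryne precursor, so ring B is the only ring formed (step 5).

Key step: step 3

Assumption: coumarin numbering (O1, C2–C4, C4a, C5–C8, C8a; side chain C1'–C3') is used for all intermediates. The descriptor at C2' stays R throughout because the priority order O > C1' > CH(CH3)2 > H never changes.

## Route

Step 1
Reactants: 1 (R)-2-hydroxy-3-methylbutanoic acid
Product: 2 methoxymethyl (2R)-2-(methoxymethoxy)-3-methylbutanoate
Conditions: MOMCl (3 equiv), iPr2NEt (4 equiv), CH2Cl2, 0 °C → rt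
Reagents that add atoms: chloromethyl methyl ether (MOMCl), COCCl
Why: Double O-alkylation (Williamson-type, through the methoxymethyl oxocarbenium ion) of carboxylate and secondary hydroxyl is standard for α-hydroxy acids and breaks no bond at C2', so the R configuration of 1 is carried over.

Step 2
Reactants: 2 methoxymethyl (2R)-2-(methoxymethoxy)-3-methylbutanoate
Product: 3 (2R)-2-(methoxymethoxy)-3-methylbutanoic acid
Conditions: LiOH, THF/H2O, 0 °C → rt; then 1 M HCl to pH 3, 0 °C
Reagents that add atoms: lithium hydroxide, [Li+].[OH-]
Why: Saponification works here because the acetal-type MOM ester is cleaved by cold LiOH while the MOM ether is inert to base, the α-alkoxy carboxylate does not enolise, and brief cold acidification spares the acetal.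

Step 3
Reactants: 3 (2R)-2-(methoxymethoxy)-3-methylbutanoic acid; 4 3-methoxy-2-(trimethylsilyl)phenyl trifluoromethanesulfonate
Product: 6 (2R)-1-(2-hydroxy-6-methoxyphenyl)-2-(methoxymethoxy)-3-methylbutan-1-one, via 3-methoxybenzyne 5 (not isolated)
Conditions: 4 (1.5 equiv), CsF (4 equiv), THF, sealed tube, 125 °C; aq NH4Cl work-up
Reagents that add atoms: none
Why: CsF deprotonates 3 and strips the silyl group from 4, triflate leaves and 3-methoxybenzyne 5 is released slowly; the carboxylate oxygen adds to the aryne carbon meta to the methoxy group (future C8a), the aryl anion thus placed at future C8 attacks the carbonyl carbon C1' of the aryl ester just formed, and the four-membered alkoxide collapses by breaking the C1'–O bond to the ketone phenoxide, so that O1–C8a and C8–C1' arise in one operation. The closest known reaction type is this same fluoride-triggered insertion of arynes into the C–O bond of carboxylic acids in hot THF, which gives ortho-hydroxyaryl ketones from aromatic and aliphatic acids, and an α-alkoxy acid is only a new member of that class. No ring of the target is closed, since the only ring is the transient benzoxete alkoxide (4-exo-trig attack), which reopens at once. No stereocentre is created: C2' comes from 1, no bond to it is made or broken, and enolisation should be slow because the ketone is born as its electron-rich caesium phenoxide, is twisted out of the ring A plane by two ortho substituents, and has its α-CH shielded by isopropyl and OMOM groups. Regioselectivity is needed and is secured by the inductively withdrawing methoxy group next to the triple bond, which distorts the aryne and stabilises negative charge at C8, so oxygen goes to C8a. Chemoselectivity for acyl capture over protonation of the aryl anion is also needed and is favoured by the aprotic medium, the high temperature and the carbonyl group held three atoms away.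

Step 4
Reactants: 6 (2R)-1-(2-hydroxy-6-methoxyphenyl)-2-(methoxymethoxy)-3-methylbutan-1-one; 7 propiolic acid
Product: 8 3-methoxy-2-[(2R)-2-(methoxymethoxy)-3-methylbutanoyl]phenyl prop-2-ynoate
Conditions: DCC, DMAP (cat.), CH2Cl2, 0 °C → rt
Reagents that add atoms: none
Why: In this Steglich esterification the carbodiimide-activated acid acylates the only free hydroxyl (the C8a phenol), while the low temperature and merely catalytic DMAP limit amine addition to the ynoate and leave C2' untouched.

Step 5
Reactants: 8 3-methoxy-2-[(2R)-2-(methoxymethoxy)-3-methylbutanoyl]phenyl prop-2-ynoate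
Product: 10 8-[(2R)-2-hydroxy-3-methylbutanoyl]-7-methoxy-2H-chromen-2-one, via MOM-protected coumarin 9 (not isolated)
Conditions: Pd(OAc)2 (5 mol %), TFA/CH2Cl2, rt; then H2O, 40 °C; aq NaHCO3 work-up
Reagents that add atoms: none
Why: In this Fujiwara-type intramolecular hydroarylation, electrophilic divalent palladium formed in TFA activates the ynoate, the only free ortho carbon of ring A (future C4a, para to the C7 methoxy group and meta to the acyl group) attacks the terminal alkyne carbon in a 6-endo-dig closure, protodemetalation completes ring B, and the same acid with added water hydrolyses the MOM acetal without breaking the C2'–O bond.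

Step 6
Reactants: 10 8-[(2R)-2-hydroxy-3-methylbutanoyl]-7-methoxy-2H-chromen-2-one; 11 3-methylbut-2-enoyl chloride (senecioyl chloride)
Product: 12 (2R)-1-(7-methoxy-2-oxo-2H-chromen-8-yl)-3-methyl-1-oxobutan-2-yl 3-methylbut-2-enoate (target)
Conditions: pyridine, DMAP (cat.), CH2Cl2, 0 °C → rt
Reagents that add atoms: none
Why: This is O-acylation of the secondary alcohol under nucleophilic catalysis, and pyridine is too weak a base to turn 11 into the vinylketene that causes deconjugation or to enolise the hindered ketone, so the C2'–O bond and its R configuration are retained.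

## Compound list

1 | (R)-2-hydroxy-3-methylbutanoic acid | CC(C)[C@@H](O)C(=O)O | starting material
2 | methoxymethyl (2R)-2-(methoxymethoxy)-3-methylbutanoate | COCOC(=O)[C@H](OCOC)C(C)C | intermediate
3 | (2R)-2-(methoxymethoxy)-3-methylbutanoic acid | OC(=O)[C@H](OCOC)C(C)C | intermediate
4 | 3-methoxy-2-(trimethylsilyl)phenyl trifluoromethanesulfonate | COc1cccc(OS(=O)(=O)C(F)(F)F)c1[Si](C)(C)C | starting material
5 | 3-methoxybenzyne (1-methoxycyclohexa-1,3-dien-5-yne) | COC1=CC=CC#C1 | intermediate
6 | (2R)-1-(2-hydroxy-6-methoxyphenyl)-2-(methoxymethoxy)-3-methylbutan-1-one | COc1cccc(O)c1C(=O)[C@H](OCOC)C(C)C | intermediate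
7 | propiolic acid | C#CC(=O)O | starting material
8 | 3-methoxy-2-[(2R)-2-(methoxymethoxy)-3-methylbutanoyl]phenyl prop-2-ynoate | COc1cccc(OC(=O)C#C)c1C(=O)[C@H](OCOC)C(C)C | intermediate
9 | 7-methoxy-8-[(2R)-2-(methoxymethoxy)-3-methylbutanoyl]-2H-chromen-2-one | COc1ccc2ccc(=O)oc2c1C(=O)[C@H](OCOC)C(C)C | intermediate
10 | 8-[(2R)-2-hydroxy-3-methylbutanoyl]-7-methoxy-2H-chromen-2-one | COc1ccc2ccc(=O)oc2c1C(=O)[C@H](O)C(C)C | intermediate
11 | 3-methylbut-2-enoyl chloride | CC(C)=CC(=O)Cl | starting material
12 | (2R)-1-(7-methoxy-2-oxo-2H-chromen-8-yl)-3-methyl-1-oxobutan-2-yl 3-methylbut-2-enoate | COc1ccc2ccc(=O)oc2c1C(=O)[C@H](OC(=O)C=C(C)C)C(C)C | target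

Total step count: 6
Longest linear sequence: 6 steps (1 → 2 → 3 → 6 → 8 → 10 → 12)

## Steps most likely to fail

**Step 3.**
- Risk: Protonation of the C8 aryl anion may outrun the acyl shift and stop the sequence at simple O-arylation. A second aryne may arylate the phenoxide. Long heating with fluoride may erode the configuration at C2' by enolisation, so the enantiomeric purity of 6 should be checked against a racemic reference.
- Fallback: It sets out from 3 and comes back at 6, and it generates the same C8 aryl anion cold and without an aryne. Acid 3 is esterified (DCC, DMAP cat., CH2Cl2) with commercial 2-bromo-3-methoxyphenol to give 2-bromo-3-methoxyphenyl (2R)-2-(methoxymethoxy)-3-methylbutanoate F1. Bromine–lithium exchange with s-BuLi in THF/Et2O at −95 °C then triggers an anionic Fries O→C acyl shift. This should deliver 6 after an aqueous NH4Cl quench.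

**Step 5.**
- Risk: The C8 acyl group lowers the nucleophilicity of ring A. Ring closure may therefore be slow compared with solvolysis of the activated aryl ester or addition of TFA across the alkyne. Early loss of the acetal could also allow migration of the propioloyl group from the phenol oxygen to the C2' oxygen.
- Fallback: It sets out from 6, bypasses step 4 and comes back at 9, building ring B from a C4 aldehyde.
  - Casnati–Skattebøl ortho-formylation (MgCl2, Et3N, paraformaldehyde, MeCN, reflux) at the only free ortho position gives 2-hydroxy-4-methoxy-3-[(2R)-2-(methoxymethoxy)-3-methylbutanoyl]benzaldehyde F2.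
  - Wittig olefination with Ph3P=CHCO2Et in hot N,N-diethylaniline leads to ethyl (Z)-3-{2-hydroxy-4-methoxy-3-[(2R)-2-(methoxymethoxy)-3-methylbutanoyl]phenyl}prop-2-enoate F3.
  - F3 lactonises in the flask to 9, and the aqueous TFA stage of step 5 then gives 10.

**Step 6.**
- Risk: γ-Deprotonation of the acylpyridinium ion (vinylketene pathway) may move the double bond out of conjugation. Acylation of the crowded carbinol between the isopropyl and aroyl groups may stall. Long exposure to amine may epimerise C2'.
- Fallback: It sets out from 10 and comes back at 12, replacing base-promoted acyl chloride chemistry by base-free Lewis acid activation. 3-Methylbut-2-enoic acid is dehydrated with DCC (0.5 equiv, CH2Cl2) to 3-methylbut-2-enoic anhydride F4. F4 acylates 10 under Sc(OTf)3 catalysis in MeCN at −20 °C → 0 °C.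

## Further compounds

F1 | step 3 | 2-bromo-3-methoxyphenyl (2R)-2-(methoxymethoxy)-3-methylbutanoate | COc1cccc(OC(=O)[C@H](OCOC)C(C)C)c1Br
F2 | step 5 | 2-hydroxy-4-methoxy-3-[(2R)-2-(methoxymethoxy)-3-methylbutanoyl]benzaldehyde | COc1ccc(C=O)c(O)c1C(=O)[C@H](OCOC)C(C)C
F3 | step 5 | ethyl (Z)-3-{2-hydroxy-4-methoxy-3-[(2R)-2-(methoxymethoxy)-3-methylbutanoyl]phenyl}prop-2-enoate | CCOC(=O)/C=C\c1ccc(OC)c(C(=O)[C@H](OCOC)C(C)C)c1O
F4 | step 6 | 3-methylbut-2-enoic anhydride | CC(C)=CC(=O)OC(=O)C=C(C)C
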